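**Plan**

1. The target is a 5,7-dihydroxyisoflavone. Ring A carries oxygen at C5, C7 and C8a (phloroglucinol pattern) and is fused to the 4-pyranone ring C, so it is a folded polyketide with the chiral chain on C6, the carbon between the two phenolic carbons.
2. The retrosynthesis cuts C7–C8 and C5–C6 of ring A. This leads back to a 5-aryl-2-methyl-4-pyranone-3-carboxylate (methyl = C8, ester carbon = C5) and a γ-silyloxy ester whose carbonyl becomes C7 and whose α-carbon becomes C6.
3. Forward, ring C with ring B attached is built first from 4-hydroxyphenylacetic acid, methyl acetoacetate and a one-carbon unit; the side-chain ester is made separately in three steps.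
4. The fragments are then joined and ring A is closed in one operation (lateral Claisen acylation, Dieckmann closure, aromatisation); one fluoride step removes both silyl groups.
5. The only stereocentre, C2'' (S), comes from the chiral pool as (S)-5-oxotetrahydrofuran-2-carboxylic acid, and none of its four bonds is made or broken afterwards.

Key step: step 7

Remark on the chemistry: chromone numbering (C2–C8a, chain C1''–C4'') is used for ring-A atoms throughout; tricarbonyl compounds 6 and 7 are drawn as keto forms but should exist as chelated enols.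

**Route**

Step 1
Reactants: 1 4-hydroxyphenylacetic acid
Product: 3 2-[4-(triisopropylsilyloxy)phenyl]acetic acid, via triisopropylsilyl ester 2 (not isolated)
Conditions: TIPSCl (2.2 equiv), imidazole, DMF, rt; then THF/1 M aq. HCl, rt
Reagents that add atoms: triisopropylsilyl chloride, CC(C)[Si](Cl)(C(C)C)C(C)C
Why: Silylation of phenol and acid followed by selective hydrolysis of the much more labile silyl ester is standard, and the aryl TIPS ether is chosen because it should withstand amide bases and methoxide yet fall to fluoride at the end.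

Step 2
Reactants: 3 2-[4-(triisopropylsilyloxy)phenyl]acetic acid; 4 methyl acetoacetate
Product: 6 methyl 2-acetyl-3-oxo-4-[4-(triisopropylsilyloxy)phenyl]butanoate, via arylacetyl chloride 5 (not isolated)
Conditions: (COCl)2, cat. DMF, CH2Cl2, 0 °C → rt, evaporate; then 4, MgCl2, pyridine, CH2Cl2, 0 °C → rt; cold dilute acid work-up
Reagents that add atoms: none
Why: MgCl2/pyridine soft-enolisation C-acylation of a β-keto ester by an acid chloride should give the 2-acyl acetoacetate as its magnesium chelate, which protects it from over-acylation and deacylation until work-up.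

Step 3
Reactants: 6 methyl 2-acetyl-3-oxo-4-[4-(triisopropylsilyloxy)phenyl]butanoate
Product: 8 methyl 2-methyl-4-oxo-5-[4-(triisopropylsilyloxy)phenyl]-4H-pyran-3-carboxylate, via enaminone 7 (not isolated)
Conditions: Me2NCH(OMe)2 (1.3 equiv), toluene, 80 °C; then AcOH, 60 °C
Reagents that add atoms: N,N-dimethylformamide dimethyl acetal, COC(OC)N(C)C
Why: Aminomethylenation should occur at the benzylic CH2, which is far more acidic than the acetyl methyl (as in benzyl methyl ketones), and the acetyl enol oxygen then displaces dimethylamine by 6-endo addition–elimination, the acyclic counterpart of the deoxybenzoin-to-isoflavone closure and of the pyranone annulation of 2-acyl-1,3-diones.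

Step 4
Reactants: 9 (S)-5-oxotetrahydrofuran-2-carboxylic acid
Product: 11 (S)-5-acetyldihydrofuran-2(3H)-one, via lactone acid chloride 10 (not isolated)
Conditions: (COCl)2, cat. DMF, CH2Cl2, rt, evaporate; then MeMgBr (1.05 equiv), Fe(acac)3 (3 mol%), THF, −78 °C
Reagents that add atoms: methylmagnesium bromide, C[Mg]Br
Why: Fe(acac)3-catalysed ketone synthesis from an acid chloride and a Grignard reagent at −78 °C is much faster than addition to the lactone or to the product ketone, so the methyl ketone should form with the stereocentre untouched.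

Step 5
Reactants: 11 (S)-5-acetyldihydrofuran-2(3H)-one
Product: 12 (S)-5-(prop-1-en-2-yl)dihydrofuran-2(3H)-one
Conditions: Zn, CH2Br2, TiCl4, THF/CH2Cl2, 0 °C → rt
Reagents that add atoms: dibromomethane, BrCBr
Why: Takai–Lombardo methylenation is non-basic and selective for ketones over lactones, so the epimerisable α-acyloxy ketone should become the isopropenyl group without loss of configuration.

Step 6
Reactants: 12 (S)-5-(prop-1-en-2-yl)dihydrofuran-2(3H)-one
Product: 15 methyl (S)-4-[(tert-butyldimethylsilyl)oxy]-5-methylhex-5-enoate, via potassium hydroxy carboxylate 13 (not isolated), via hydroxy methyl ester 14 (not isolated)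
Conditions: KOH (1.0 equiv), MeOH/H2O, rt, evaporate to dryness; MeI, DMF, 0 °C → rt; then imidazole, TBSCl, rt
Reagents that add atoms: potassium hydroxide, [K+].[OH-]; iodomethane, CI; tert-butyldimethylsilyl chloride, CC(C)(C)[Si](C)(C)Cl
Why: Lactone saponification, SN2 O-methylation of the carboxylate and silylation of the freed secondary alcohol in one flask avoid isolating the γ-hydroxy ester, which would relactonise, and no bond to the stereocentre is broken.

Step 7
Reactants: 8 methyl 2-methyl-4-oxo-5-[4-(triisopropylsilyloxy)phenyl]-4H-pyran-3-carboxylate; 15 methyl (S)-4-[(tert-butyldimethylsilyl)oxy]-5-methylhex-5-enoate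
Product: 17 6-[(2S)-2-[(tert-butyldimethylsilyl)oxy]-3-methylbut-3-en-1-yl]-5,7-dihydroxy-3-[4-(triisopropylsilyloxy)phenyl]-4H-chromen-4-one, via Claisen keto ester 16 (not isolated)
Conditions: 8 (2.0 equiv), LiN(iPr)2 (LDA, 2.0 equiv), THF, −78 °C; 15 (1.0 equiv), −78 → −40 °C; LDA (2.5 equiv), −78 → 0 °C; AcOH quench (excess 8 should be recoverable)
Reagents that add atoms: none
Why: Proposed new method: LDA deprotonates the 2-methyl group of 8, which is vinylogous to both the ring ketone and the ester, and the dienolate is acylated at that exocyclic carbon by 15 (C7–C8), keto ester 16 then resting as its C8 enolate; a second charge of LDA gives the C6,C8-dianion, whose C6 terminus attacks the ring ester (C5–C6), and the resulting 1,3-dione anion is already the aromatic 5,7-diphenoxide. The closest known reaction types are the tandem lateral Claisen–Dieckmann condensation of ortho-toluate anions with esters to naphthalene-1,3-diols and the biomimetic Claisen cyclisation of polyketo esters, with the pyranone here playing the part of the arene. Ring A closes by a 6-exo-trig Dieckmann attack of the C6 carbanion on the ester carbonyl, the only ring size within reach. No stereocentre is formed: C2'' is a spectator that has no acidic hydrogen and, lying two carbons from the C6 carbanion, cannot be lost by β-elimination. The step needs lateral acylation instead of attack at the ester-bearing ring carbon or conjugate addition to the O–CH= carbon of the pyranone (the future C2), which the doubly vinylogous acidity of the methyl group and the hindered base should secure; it needs C- instead of O-cyclisation of 16, secured by forming the dianion before warming; and self-condensation of 15 is avoided by having no free amide base present while the ester is consumed. Because O1 and ring B are already fixed in the pyranone, the chain can only end at C6 and not at C8.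

Step 8
Reactants: 17 6-[(2S)-2-[(tert-butyldimethylsilyl)oxy]-3-methylbut-3-en-1-yl]-5,7-dihydroxy-3-[4-(triisopropylsilyloxy)phenyl]-4H-chromen-4-one
Product: 18 5,7-dihydroxy-6-[(2S)-2-hydroxy-3-methylbut-3-en-1-yl]-3-(4-hydroxyphenyl)-4H-chromen-4-one
Conditions: Bu4NF (4 equiv), AcOH (4 equiv), THF, 0 °C → rt
Reagents that add atoms: none
Why: Fluoride-driven desilylation should cleave both the aryl TIPS and the secondary TBS ether, and the acetic acid buffer keeps the medium near neutral so that the phenols cannot add to the isopropenyl group as they might under acid.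

**Compound list**

1 | 4-hydroxyphenylacetic acid | OC(=O)Cc1ccc(O)cc1 | starting material
2 | triisopropylsilyl 2-[4-(triisopropylsilyloxy)phenyl]acetate | CC(C)[Si](C(C)C)(C(C)C)OC(=O)Cc1ccc(O[Si](C(C)C)(C(C)C)C(C)C)cc1 | intermediate
3 | 2-[4-(triisopropylsilyloxy)phenyl]acetic acid | OC(=O)Cc1ccc(O[Si](C(C)C)(C(C)C)C(C)C)cc1 | intermediate
4 | methyl acetoacetate | CC(=O)CC(=O)OC | starting material
5 | 2-[4-(triisopropylsilyloxy)phenyl]acetyl chloride | ClC(=O)Cc1ccc(O[Si](C(C)C)(C(C)C)C(C)C)cc1 | intermediate
6 | methyl 2-acetyl-3-oxo-4-[4-(triisopropylsilyloxy)phenyl]butanoate | COC(=O)C(C(C)=O)C(=O)Cc1ccc(O[Si](C(C)C)(C(C)C)C(C)C)cc1 | intermediate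
7 | methyl 2-acetyl-5-(dimethylamino)-3-oxo-4-[4-(triisopropylsilyloxy)phenyl]pent-4-enoate | COC(=O)C(C(C)=O)C(=O)C(=CN(C)C)c1ccc(O[Si](C(C)C)(C(C)C)C(C)C)cc1 | intermediate
8 | methyl 2-methyl-4-oxo-5-[4-(triisopropylsilyloxy)phenyl]-4H-pyran-3-carboxylate | COC(=O)c1c(C)occ(-c2ccc(O[Si](C(C)C)(C(C)C)C(C)C)cc2)c1=O | intermediate
9 | (S)-5-oxotetrahydrofuran-2-carboxylic acid | OC(=O)[C@@H]1CCC(=O)O1 | starting material
10 | (S)-5-oxotetrahydrofuran-2-carbonyl chloride | ClC(=O)[C@@H]1CCC(=O)O1 | intermediate
11 | (S)-5-acetyldihydrofuran-2(3H)-one | CC(=O)[C@@H]1CCC(=O)O1 | intermediate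
12 | (S)-5-(prop-1-en-2-yl)dihydrofuran-2(3H)-one | C=C(C)[C@@H]1CCC(=O)O1 | intermediate
13 | potassium (S)-4-hydroxy-5-methylhex-5-enoate | C=C(C)[C@@H](O)CCC(=O)[O-].[K+] | intermediate
14 | methyl (S)-4-hydroxy-5-methylhex-5-enoate | C=C(C)[C@@H](O)CCC(=O)OC | intermediate
15 | methyl (S)-4-[(tert-butyldimethylsilyl)oxy]-5-methylhex-5-enoate | C=C(C)[C@@H](O[Si](C)(C)C(C)(C)C)CCC(=O)OC | intermediate
16 | methyl 2-[(5S)-5-[(tert-butyldimethylsilyl)oxy]-6-methyl-2-oxohept-6-en-1-yl]-4-oxo-5-[4-(triisopropylsilyloxy)phenyl]-4H-pyran-3-carboxylate | C=C(C)[C@@H](O[Si](C)(C)C(C)(C)C)CCC(=O)Cc1occ(-c2ccc(O[Si](C(C)C)(C(C)C)C(C)C)cc2)c(=O)c1C(=O)OC | intermediate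
17 | 6-[(2S)-2-[(tert-butyldimethylsilyl)oxy]-3-methylbut-3-en-1-yl]-5,7-dihydroxy-3-[4-(triisopropylsilyloxy)phenyl]-4H-chromen-4-one | C=C(C)[C@@H](O[Si](C)(C)C(C)(C)C)Cc1c(O)cc2occ(-c3ccc(O[Si](C(C)C)(C(C)C)C(C)C)cc3)c(=O)c2c1O | intermediate
18 | 5,7-dihydroxy-6-[(2S)-2-hydroxy-3-methylbut-3-en-1-yl]-3-(4-hydroxyphenyl)-4H-chromen-4-one | C=C(C)[C@@H](O)Cc1c(O)cc2occ(-c3ccc(O)cc3)c(=O)c2c1O | target

**Step count and risks**

Total: 8 steps. Longest linear sequence: 5 steps (1 → 2 → 3 → 7 → 8; the branch 4 → 5 → 6 → 7 → 8 is equally long).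

Steps most likely to fail:

1. Step 7. Proton transfer from the freshly formed keto ester to the dienolate, or enolisation of the acyl donor, may stall the acylation. The mono-enolate may also close through oxygen onto the ring ester before the dianion exists. The fallback uses only known reactions, sets out from 1 and rejoins the route at 18. Friedel–Crafts acylation of phloroglucinol with 1 in BF3·Et2O should give 2-(4-hydroxyphenyl)-1-(2,4,6-trihydroxyphenyl)ethan-1-one F1, and DMF/MsCl added to the same flask should close it to genistein F2. MOMCl/iPr2NEt should give the 7,4'-bis-MOM ether F3, the chelated 5-OH staying free. BnMe3N·ICl2/CaCO3 should iodinate ortho to that free 5-OH to give the 6-iodide F4, and NaH/MOMCl then caps the 5-OH to give the tris-MOM iodide F5. Suzuki coupling with prenylboronic acid pinacol ester (Pd(dppf)Cl2, K3PO4, conditions selective for the linear product) should give the 6-prenyl compound F6. Shi epoxidation with the enantiomer of the fructose-derived ketone that delivers the (S)-epoxide should give the epoxide F7. Base-induced epoxide-to-allylic-alcohol isomerisation (Al(OiPr)3, toluene, heat) should give the tris-MOM allylic alcohol F8. Non-acidic MOM removal (TMSOTf, 2,2'-bipyridyl, then water) returns 18.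

2. Step 3. Aminomethylenation may take place at the acetyl methyl instead of the benzylic carbon, or the liberated dimethylamine and methanol may deacylate the tricarbonyl. The fallback attaches the aryl group last; it sets out from 4 and rejoins at 8. C-acylation of 4 with (E)-3-ethoxyacryloyl chloride (MgCl2, pyridine) should give methyl (E)-2-acetyl-5-ethoxy-3-oxopent-4-enoate F9. TsOH in toluene should cyclise it with loss of ethanol to methyl 2-methyl-4-oxo-4H-pyran-3-carboxylate F10. Electrophilic bromination at C5 (NBS, MeCN, dark) should give methyl 5-bromo-2-methyl-4-oxo-4H-pyran-3-carboxylate F11. Suzuki coupling with 4-hydroxyphenylboronic acid (Pd(PPh3)4, Na2CO3, DME/H2O) should give methyl 5-(4-hydroxyphenyl)-2-methyl-4-oxo-4H-pyran-3-carboxylate F12, and TIPSCl/imidazole converts it into 8.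

3. Step 6. The γ-hydroxy ester may relactonise before the silyl group is on. The fallback silylates at the carboxylate stage and esterifies last, so that a free γ-hydroxy ester never exists; it sets out from 12 (saponified as before to 13) and rejoins at 15. The dry salt 13 with excess TBSCl/imidazole in DMF should give tert-butyldimethylsilyl (S)-4-[(tert-butyldimethylsilyl)oxy]-5-methylhex-5-enoate F13. K2CO3 in aqueous MeOH/THF should cleave only the silyl ester to give (S)-4-[(tert-butyldimethylsilyl)oxy]-5-methylhex-5-enoic acid F14, and TMSCHN2 in toluene/MeOH then gives 15.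

**Further compounds**

F1 | step 7 | 2-(4-hydroxyphenyl)-1-(2,4,6-trihydroxyphenyl)ethan-1-one | O=C(Cc1ccc(O)cc1)c1c(O)cc(O)cc1O
F2 | step 7 | genistein, 5,7-dihydroxy-3-(4-hydroxyphenyl)-4H-chromen-4-one | O=c1c(-c2ccc(O)cc2)coc2cc(O)cc(O)c12
F3 | step 7 | 5-hydroxy-7-(methoxymethoxy)-3-[4-(methoxymethoxy)phenyl]-4H-chromen-4-one | COCOc1ccc(-c2coc3cc(OCOC)cc(O)c3c2=O)cc1
F4 | step 7 | 5-hydroxy-6-iodo-7-(methoxymethoxy)-3-[4-(methoxymethoxy)phenyl]-4H-chromen-4-one | COCOc1ccc(-c2coc3cc(OCOC)c(I)c(O)c3c2=O)cc1
F5 | step 7 | 6-iodo-5,7-bis(methoxymethoxy)-3-[4-(methoxymethoxy)phenyl]-4H-chromen-4-one | COCOc1ccc(-c2coc3cc(OCOC)c(I)c(OCOC)c3c2=O)cc1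
F6 | step 7 | 5,7-bis(methoxymethoxy)-3-[4-(methoxymethoxy)phenyl]-6-(3-methylbut-2-en-1-yl)-4H-chromen-4-one | COCOc1ccc(-c2coc3cc(OCOC)c(CC=C(C)C)c(OCOC)c3c2=O)cc1
F7 | step 7 | 6-{[(2S)-3,3-dimethyloxiran-2-yl]methyl}-5,7-bis(methoxymethoxy)-3-[4-(methoxymethoxy)phenyl]-4H-chromen-4-one | COCOc1ccc(-c2coc3cc(OCOC)c(C[C@@H]4OC4(C)C)c(OCOC)c3c2=O)cc1
F8 | step 7 | 6-[(2S)-2-hydroxy-3-methylbut-3-en-1-yl]-5,7-bis(methoxymethoxy)-3-[4-(methoxymethoxy)phenyl]-4H-chromen-4-one | C=C(C)[C@@H](O)Cc1c(OCOC)cc2occ(-c3ccc(OCOC)cc3)c(=O)c2c1OCOC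
F9 | step 3 | methyl (E)-2-acetyl-5-ethoxy-3-oxopent-4-enoate | CCO/C=C/C(=O)C(C(C)=O)C(=O)OC
F10 | step 3 | methyl 2-methyl-4-oxo-4H-pyran-3-carboxylate | COC(=O)c1c(C)occc1=O
F11 | step 3 | methyl 5-bromo-2-methyl-4-oxo-4H-pyran-3-carboxylate | COC(=O)c1c(C)occ(Br)c1=O
F12 | step 3 | methyl 5-(4-hydroxyphenyl)-2-methyl-4-oxo-4H-pyran-3-carboxylate | COC(=O)c1c(C)occ(-c2ccc(O)cc2)c1=O
F13 | step 6 | tert-butyldimethylsilyl (S)-4-[(tert-butyldimethylsilyl)oxy]-5-methylhex-5-enoate | C=C(C)[C@@H](O[Si](C)(C)C(C)(C)C)CCC(=O)O[Si](C)(C)C(C)(C)C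
F14 | step 6 | (S)-4-[(tert-butyldimethylsilyl)oxy]-5-methylhex-5-enoic acid | C=C(C)[C@@H](O[Si](C)(C)C(C)(C)C)CCC(=O)O
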